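Numbering: C1 (CHOAc), C2 (CHOBz), C3=C4, C5 and C6 (epoxide CH and quaternary C), C7 (CH2OBz). The six-membered ring is cut at C3=C4 and C1–C6 into two dienyl carbinols, penta-1,4-dien-3-ol (C1–C3) and its resolved 2-(silyloxymethyl) analogue (C4–C7). A temporary diisopropylsilylene joins them through O2 and O5; one double ring-closing metathesis then forms C3=C4 and C1=C6 together, giving the carbocycle as a silylene-bridged cyclohexa-1,4-diene. The step exploits the cis-1,4 relation of the C2 and C5 oxygens across C3=C4: only the O–Si–O-bridged boat can close, which fixes C2. The extra unsaturation at C1=C6 is removed later by epoxidation anti to the bridge and Payne rearrangement to the C1 carbinol and the C5–C6 epoxide.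

Key step: step 6

Remark: "upper face" means the ring face that carries the epoxide oxygen in 16. Compounds 3–5 are racemic.
Assumption: Candida antarctica lipase B acetylates the (R)-enantiomer of 5 (its usual preference for secondary alcohols with one small substituent), so the (S)-alcohol 6 is the one recovered.

Step 1
Reactants: 1 prop-2-enal (acrolein); 2 methyl prop-2-enoate
Product: 3 methyl 3-hydroxy-2-methylidenepent-4-enoate (racemic)
Conditions: DABCO (0.3 equiv), excess 2 as solvent, 0 °C to rt
Reagents that add atoms: none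
Why: Morita–Baylis–Hillman reaction, in which the DABCO–acrylate enolate adds 1,2 to the aldehyde of 1 and loss of DABCO gives the bis-allylic alcohol; its stereocenter (later C5) is racemic and is resolved in step 4.

Step 2
Reactants: 3 methyl 3-hydroxy-2-methylidenepent-4-enoate
Product: 4 2-methylidenepent-4-ene-1,3-diol (racemic)
Conditions: iBu2AlH (3.3 equiv), CH2Cl2, −78 to 0 °C; aq. potassium sodium tartrate
Reagents that add atoms: none
Why: Hydride reduction of the conjugated ester by 1,2-delivery from iBu2AlH should give the allylic primary alcohol without touching either alkene.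

Step 3
Reactants: 4 2-methylidenepent-4-ene-1,3-diol
Product: 5 2-{[(tert-butyldimethylsilyl)oxy]methyl}penta-1,4-dien-3-ol (racemic)
Conditions: TBSCl (1.05 equiv), imidazole, CH2Cl2, −20 to 0 °C
Reagents that add atoms: tert-butylchlorodimethylsilane, CC(C)(C)[Si](C)(C)Cl
Why: Kinetic monosilylation, because the primary allylic hydroxyl reacts much faster than the hindered secondary bis-allylic one.

Step 4
Reactants: 5 racemic silyl ether
Product: 6 (3S)-2-{[(tert-butyldimethylsilyl)oxy]methyl}penta-1,4-dien-3-ol
Conditions: immobilised Candida antarctica lipase B, vinyl acetate (3 equiv), MTBE, 30 °C, stopped just past half conversion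
Reagents that add atoms: none
Why: Enzymatic kinetic resolution by transesterification, in which the (R)-alcohol (vinyl in the small pocket) should be acetylated and the (S)-alcohol recovered; this sets C5 of the target.

Step 5
Reactants: 7 penta-1,4-dien-3-ol; 6 (S)-alcohol
Product: 9 mixed diisopropylsilaketal, via chlorosilane 8 (not isolated)
Conditions: 7, iPr2SiCl2 (3 equiv), Et3N, CH2Cl2, 0 °C; excess silane evaporated; then 6, imidazole, DMF, rt
Reagents that add atoms: dichlorodi(propan-2-yl)silane, CC(C)[Si](Cl)(Cl)C(C)C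
Why: Stepwise silyl ether formation on a dichlorosilane (temporary silicon tether), in which excess silane limits the first substitution to one chloride and 6 then displaces the second, so that the mixed silaketal is formed; no stereocenter is touched.

Step 6
Reactants: 9 mixed diisopropylsilaketal
Product: 11 silylene-bridged cyclohexa-1,4-diene, via monocyclic dioxasilepine 10 (not isolated)
Conditions: second-generation Grubbs catalyst RuCl2(=CHPh)(H2IMes)(PCy3) (10 mol%), 1,4-benzoquinone (20 mol%), toluene (0.005 M), 80 °C
Reagents that add atoms: none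
Why: Ruthenium-alkylidene olefin metathesis, loaded at the monosubstituted vinyl groups, should first close the dioxasilepine 10 through C3=C4 and then join the remaining vinyl group to the 1,1-disubstituted alkene through C1=C6, so that the six-membered carbocycle appears as the ring shared by two silepine rings (a [3+3] union of two pentadienyl units). The closest known reaction type is temporary silicon-tethered ring-closing metathesis of bis(allyloxy)silanes, here run twice in one flask as a double ring-closing metathesis. Each closure is a seven-membered ring-closing metathesis within the tether, the second one transannular, giving the 2,4-dioxa-3-silabicyclo[3.2.2]nonadiene with both alkenes necessarily Z. The new stereocenter C2 arises from the prochiral carbinol carbon of the divinyl unit and is controlled by C5 through the tether, because the O–Si–O bridge can span only cis oxygens of the boat cyclohexa-1,4-diene, and a monocycle closed on the wrong vinyl group can reopen and re-close by reversible metathesis. The step needs intramolecular hetero-coupling instead of oligomerisation, which the tether and high dilution secure, and it needs the bis-allylic product not to isomerise to an arene, for which 1,4-benzoquinone is added to intercept ruthenium hydrides.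

Step 7
Reactants: 11 silylene-bridged cyclohexa-1,4-diene
Product: 12 epoxide of 11 at C1–C6, oxygen anti to the O–Si–O bridge
Conditions: mCPBA (1.1 equiv), NaHCO3, CH2Cl2, −20 to 0 °C
Reagents that add atoms: 3-chloroperoxybenzoic acid, OOC(=O)c1cccc(Cl)c1
Why: Prilezhaev epoxidation, in which the peracid should attack the trisubstituted, more nucleophilic C1=C6 alkene from the face not covered by the Si(iPr)2 bridge, so that the epoxide oxygen ends trans to O2 and O5 (sets C1, and C6 provisionally).

Step 8
Reactants: 12 epoxy silaketal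
Product: 13 (1R,2S,5R,6S)-1-(hydroxymethyl)-7-oxabicyclo[4.1.0]hept-3-ene-2,5-diol
Conditions: TBAF/AcOH (1:1, 4 equiv), THF, 0 °C to rt
Reagents that add atoms: none
Why: Fluoride-induced desilylation cleaves the silaketal and the primary silyl ether, while the acetic acid buffer keeps the medium non-basic so that the epoxide neither opens nor migrates at this stage.

Step 9
Reactants: 13 epoxy triol
Product: 14 (1R,2S,3R,6S)-1-(hydroxymethyl)-7-oxabicyclo[4.1.0]hept-4-ene-2,3-diol
Conditions: t-BuOK (1.1 equiv), THF/t-BuOH, 0 °C to rt; then AcOH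
Reagents that add atoms: none
Why: Payne rearrangement, in which the C5 alkoxide (trans to the epoxide) attacks C6 from the rear in a 3-exo-tet closure with inversion at C6, placing the C5–C6 epoxide on the upper face and freeing O1 on the lower face; the equilibrium should favour this trisubstituted vinyl epoxide because its C1 alkoxide is held by the neighbouring C2 and C7 hydroxyls.

Step 10
Reactants: 14 rearranged epoxy triol
Product: 15 [(1R,2S,3R,6S)-3-(benzoyloxy)-2-hydroxy-7-oxabicyclo[4.1.0]hept-4-en-1-yl]methyl benzoate
Conditions: BzCl (2.1 equiv), pyridine, CH2Cl2, −40 to −10 °C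
Reagents that add atoms: benzoyl chloride, O=C(Cl)c1ccccc1
Why: Rate-controlled acylation, in which the primary C7 hydroxyl and the allylic C2 hydroxyl should react before the C1 hydroxyl, which is flanked by the quaternary epoxide carbon C6.

Step 11
Reactants: 15 dibenzoate alcohol
Product: 16 (1S,2S,3R,6S)-2-(acetyloxy)-1-[(benzoyloxy)methyl]-7-oxabicyclo[4.1.0]hept-4-en-3-yl benzoate
Conditions: Ac2O, DMAP (cat.), pyridine, CH2Cl2, 0 °C to rt
Reagents that add atoms: acetic anhydride, CC(=O)OC(C)=O
Why: DMAP-catalysed acetylation of the remaining hindered secondary hydroxyl under conditions that should neither move the benzoates nor open the vinyl epoxide.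

Compound list
1 | prop-2-enal (acrolein) | C=CC=O | starting material
2 | methyl prop-2-enoate (methyl acrylate) | C=CC(=O)OC | starting material
3 | methyl 3-hydroxy-2-methylidenepent-4-enoate (racemic) | C=CC(O)C(=C)C(=O)OC | intermediate
4 | 2-methylidenepent-4-ene-1,3-diol (racemic) | C=CC(O)C(=C)CO | intermediate
5 | 2-{[(tert-butyldimethylsilyl)oxy]methyl}penta-1,4-dien-3-ol (racemic) | C=CC(O)C(=C)CO[Si](C)(C)C(C)(C)C | intermediate
6 | (3S)-2-{[(tert-butyldimethylsilyl)oxy]methyl}penta-1,4-dien-3-ol | C=C[C@H](O)C(=C)CO[Si](C)(C)C(C)(C)C | intermediate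
7 | penta-1,4-dien-3-ol | C=CC(O)C=C | starting material
8 | chloro(penta-1,4-dien-3-yloxy)di(propan-2-yl)silane | C=CC(C=C)O[Si](Cl)(C(C)C)C(C)C | intermediate
9 | {[(3S)-2-{[(tert-butyldimethylsilyl)oxy]methyl}penta-1,4-dien-3-yl]oxy}(penta-1,4-dien-3-yloxy)di(propan-2-yl)silane | C=CC(C=C)O[Si](C(C)C)(C(C)C)O[C@@H](C=C)C(=C)CO[Si](C)(C)C(C)(C)C | intermediate
10 | (4S,7S)-4-(3-{[tert-butyl(dimethyl)silyl]oxy}prop-1-en-2-yl)-7-ethenyl-2,2-di(propan-2-yl)-4,7-dihydro-1,3,2-dioxasilepine (cis) | CC(C)[Si]1(C(C)C)O[C@@H](C=C)/C=C\[C@H](O1)C(=C)CO[Si](C)(C)C(C)(C)C | intermediate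
11 | (1R,5S)-6-{[(tert-butyldimethylsilyl)oxy]methyl}-3,3-di(propan-2-yl)-2,4-dioxa-3-silabicyclo[3.2.2]nona-6,8-diene | CC(C)[Si]3(C(C)C)O[C@@H]1C=C[C@H](O3)C(CO[Si](C)(C)C(C)(C)C)=C1 | intermediate
12 | 6,7-epoxide of 11 with the epoxide oxygen anti to the O–Si–O bridge (C1 S, C2 R, C5 S, C6 S in the overview numbering) | CC(C)[Si]3(C(C)C)O[C@@H]1C=C[C@H](O3)[C@@]2(CO[Si](C)(C)C(C)(C)C)O[C@@H]12 | intermediate
13 | (1R,2S,5R,6S)-1-(hydroxymethyl)-7-oxabicyclo[4.1.0]hept-3-ene-2,5-diol | O[C@@H]1C=C[C@H](O)[C@@]2(CO)O[C@@H]12 | intermediate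
14 | (1R,2S,3R,6S)-1-(hydroxymethyl)-7-oxabicyclo[4.1.0]hept-4-ene-2,3-diol | O[C@H]1[C@H](O)C=C[C@@H]2O[C@@]21CO | intermediate
15 | [(1R,2S,3R,6S)-3-(benzoyloxy)-2-hydroxy-7-oxabicyclo[4.1.0]hept-4-en-1-yl]methyl benzoate | O[C@H]1[C@H](OC(=O)c2ccccc2)C=C[C@@H]2O[C@@]21COC(=O)c1ccccc1 | intermediate
16 | (1S,2S,3R,6S)-2-(acetyloxy)-1-[(benzoyloxy)methyl]-7-oxabicyclo[4.1.0]hept-4-en-3-yl benzoate | CC(=O)O[C@H]1[C@H](OC(=O)c2ccccc2)C=C[C@@H]2O[C@@]21COC(=O)c1ccccc1 | target

Total step count: 11. Longest linear sequence: 11 steps (1 and 2 to 16); 7 enters at step 5.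

Steps most likely to fail

Step 6. What may go wrong: the second, transannular closure to the bridged bicycle may stall at the monocycle, or oligomerisation and ruthenium-hydride isomerisation with aromatisation may take over. The fallback sets out from 9 and comes back at 13; it separates the two ring closures and gives up the bridge before the second one. First-generation Grubbs catalyst RuCl2(=CHPh)(PCy3)2 should close only the vinyl–vinyl pair of 9, and the cis-monocycle 10 is isolated this time. TBAF removes all silicon to give (3S,4Z,6S)-2-methylideneocta-4,7-diene-1,3,6-triol F1, and TBSOTf/2,6-lutidine gives its tris(tert-butyldimethylsilyl) ether F2. Ring-closing metathesis with second-generation Hoveyda–Grubbs catalyst RuCl2(=CH-C6H4-2-OiPr)(H2IMes) then closes an unstrained six-membered ring to (3R,6S)-3,6-bis[(tert-butyldimethylsilyl)oxy]-1-{[(tert-butyldimethylsilyl)oxy]methyl}cyclohexa-1,4-diene F3. mCPBA epoxidises its trisubstituted alkene anti to the two cis silyloxy groups to give the tris-silylated epoxide F4, and TBAF/AcOH gives 13.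

Step 9. What may go wrong: the alkoxide equilibration may stop at a mixture, by epoxide migration towards C1–C2 or to the exocyclic C6–C7 position, or the vinyl epoxide may be opened by base. The fallback sets out from 13 and comes back at 16; it replaces the Payne rearrangement by a reductive epoxide-to-allylic-alcohol transposition and puts the epoxidation last. Benzoylation of 13 at O7 and O2 (BzCl, pyridine, low temperature; O5 is shielded by C6) gives [(1R,2S,5R,6S)-5-(benzoyloxy)-2-hydroxy-7-oxabicyclo[4.1.0]hept-3-en-1-yl]methyl benzoate F5. MsCl/Et3N gives its methanesulfonate F6. NaI and Zn in DMF (through the allylic iodide) bring about reductive elimination with opening of the epoxide, which leaves the C1 configuration intact and gives [(5R,6R)-5-(benzoyloxy)-6-hydroxycyclohexa-1,3-dien-1-yl]methyl benzoate F7. Ac2O/DMAP gives [(5R,6R)-6-(acetyloxy)-5-(benzoyloxy)cyclohexa-1,3-dien-1-yl]methyl benzoate F8, and mCPBA should epoxidise the trisubstituted C5=C6 alkene anti to the neighbouring acetate to give 16.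

Step 10. What may go wrong: poor discrimination between the two secondary hydroxyls, with over-benzoylation or acylation at O1, and acyl migration between O1 and O2. The fallback sets out from 14 and comes back at 15; it masks O1 together with O7 instead of relying on rates. tBu2Si(OTf)2/2,6-lutidine should tie the 1,3-related O1 and O7 into the six-membered di-tert-butylsilylene of 14 F9. BzCl then acylates the only free hydroxyl to give the O2-benzoate of that silylene F10. TBAF/AcOH removes the silylene to give (1R,2S,3R,6S)-2-hydroxy-1-(hydroxymethyl)-7-oxabicyclo[4.1.0]hept-4-en-3-yl benzoate F11, and BzCl (1 equiv, −78 °C) benzoylates the primary hydroxyl to reach 15.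

Further compounds
F1 | step 6 | (3S,4Z,6S)-2-methylideneocta-4,7-diene-1,3,6-triol | O[C@@H](C=C)/C=C\[C@H](O)C(=C)CO
F2 | step 6 | tris(tert-butyldimethylsilyl) ether of F1 | CC(C)(C)[Si](C)(C)O[C@@H](C=C)/C=C\[C@H](O[Si](C)(C)C(C)(C)C)C(=C)CO[Si](C)(C)C(C)(C)C
F3 | step 6 | (3R,6S)-3,6-bis[(tert-butyldimethylsilyl)oxy]-1-{[(tert-butyldimethylsilyl)oxy]methyl}cyclohexa-1,4-diene | CC(C)(C)[Si](C)(C)O[C@@H]1C=C[C@H](O[Si](C)(C)C(C)(C)C)C(CO[Si](C)(C)C(C)(C)C)=C1
F4 | step 6 | 1,2-epoxide of F3 with the epoxide oxygen anti to the silyloxy groups (tris-silyl ether of 13) | CC(C)(C)[Si](C)(C)O[C@@H]1C=C[C@H](O[Si](C)(C)C(C)(C)C)[C@@]2(CO[Si](C)(C)C(C)(C)C)O[C@@H]12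
F5 | step 9 | [(1R,2S,5R,6S)-5-(benzoyloxy)-2-hydroxy-7-oxabicyclo[4.1.0]hept-3-en-1-yl]methyl benzoate | O=C(O[C@@H]1C=C[C@H](O)[C@@]2(COC(=O)c3ccccc3)O[C@@H]12)c1ccccc1
F6 | step 9 | methanesulfonate of F5 at the C5 oxygen (overview numbering) | O=C(O[C@@H]1C=C[C@H](OS(C)(=O)=O)[C@@]2(COC(=O)c3ccccc3)O[C@@H]12)c1ccccc1
F7 | step 9 | [(5R,6R)-5-(benzoyloxy)-6-hydroxycyclohexa-1,3-dien-1-yl]methyl benzoate | O[C@H]1[C@H](OC(=O)c2ccccc2)C=CC=C1COC(=O)c1ccccc1
F8 | step 9 | [(5R,6R)-6-(acetyloxy)-5-(benzoyloxy)cyclohexa-1,3-dien-1-yl]methyl benzoate | CC(=O)O[C@H]1[C@H](OC(=O)c2ccccc2)C=CC=C1COC(=O)c1ccccc1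
F9 | step 10 | di-tert-butylsilylene of 14 bridging the C1 and C7 oxygens | CC(C)(C)[Si]3(C(C)(C)C)O[C@H]1[C@H](O)C=C[C@@H]2O[C@@]21CO3
F10 | step 10 | benzoate of F9 at the C2 oxygen | CC(C)(C)[Si]3(C(C)(C)C)O[C@H]1[C@H](OC(=O)c4ccccc4)C=C[C@@H]2O[C@@]21CO3
F11 | step 10 | (1R,2S,3R,6S)-2-hydroxy-1-(hydroxymethyl)-7-oxabicyclo[4.1.0]hept-4-en-3-yl benzoate | O[C@H]1[C@H](OC(=O)c3ccccc3)C=C[C@@H]2O[C@@]21CO
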